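Assumption: (S)-4-methylcyclopent-2-en-1-one (1) is bought as the single enantiomer.

## Retrosynthetic overview

1. The acid comes from the aldehyde (oxidation) and the styryl group from a vinyl group (Heck arylation).
2. Ring B (the cyclohexene) is formed last, by a ring-closing metathesis that selects one of two vinyl groups on C5 and so sets C5.
3. The C4–C5 bond between the two quaternary carbons is made by a stereospecific pinacol-type 1,2-shift of the bis(vinyl) quaternary carbon onto a tertiary carbinol carbon; this sets C4 and creates the CHO group.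
4. The diol for the shift comes from central-carbon pentadienylation of an α-silyloxy aldehyde; its tertiary carbinol is set by a catalytic Mukaiyama aldol with methyl pyruvate.
5. Ring A (the cyclopentene) is there from the start: conjugate addition to 1, then enol triflate ethylation.

## Route

Step 1
Reactants: 1 (S)-4-methylcyclopent-2-en-1-one; 2 2-bromobut-1-ene
Product: 5 triethyl{[(3R,4S)-3-(but-1-en-2-yl)-4-methylcyclopent-1-en-1-yl]oxy}silane, via but-1-en-2-ylmagnesium bromide 3 (not isolated), via the bromomagnesium enolate 4 (not isolated)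
Conditions: 2, Mg, THF; then CuBr·SMe2 (5 mol%), Et3SiCl, DMPU, 1, THF, −78 °C
Reagents that add atoms: chlorotriethylsilane, CC[Si](CC)(CC)Cl
Why: Copper-catalysed conjugate addition of the alkenyl Grignard reagent puts the butenyl group on C3 anti to the C4 methyl group (3R, trans), and the enolate is trapped on oxygen as the regiodefined silyl enol ether.

Step 2
Reactants: 5; 6 methyl pyruvate
Product: 7 methyl (2S)-2-[(1R,2R,3S)-2-(but-1-en-2-yl)-3-methyl-5-oxocyclopentyl]-2-[(triethylsilyl)oxy]propanoate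
Conditions: Cu(OTf)2 (10 mol%), 2,2′-(propane-2,2-diyl)bis[(4S)-4-tert-butyl-4,5-dihydro-1,3-oxazole] (11 mol%), CH2Cl2, −78 °C; neutral work-up
Reagents that add atoms: none
Why: Mukaiyama aldol addition under bis(oxazoline)–copper catalysis (Evans pyruvate aldol): the enol ether attacks the Si face of the chelated pyruvate ketone (catalyst control, 2S carbinol) from its own face anti to the butenyl group (substrate control, ring C1 trans to C2), and the silyl group moves to the new tertiary alkoxide.

Step 3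
Reactants: 7
Product: 8 methyl (2S)-2-[(1R,4R,5R)-5-(but-1-en-2-yl)-4-methyl-2-{[(trifluoromethyl)sulfonyl]oxy}cyclopent-2-en-1-yl]-2-[(triethylsilyl)oxy]propanoate
Conditions: KN(SiMe3)2, THF, −78 °C; PhNTf2
Reagents that add atoms: N-phenylbis(trifluoromethanesulfonimide), O=S(=O)(N(c1ccccc1)S(=O)(=O)C(F)(F)F)C(F)(F)F
Why: Kinetic deprotonation at the unhindered ring CH2 and O-triflation (enol triflate formation) fix the position of the later ring A double bond; the ester has no α-hydrogen, the silyl ether blocks retro-aldol cleavage, and no stereocentre is touched.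

Step 4
Reactants: 8
Product: 9 methyl (2S)-2-[(1S,4S,5R)-5-(but-1-en-2-yl)-2-ethyl-4-methylcyclopent-2-en-1-yl]-2-[(triethylsilyl)oxy]propanoate
Conditions: Fe(acac)3 (5 mol%), EtMgBr, THF/NMP, −30 °C
Reagents that add atoms: ethylmagnesium bromide, CC[Mg]Br
Why: Iron-catalysed Kumada-type cross-coupling of the alkenyl triflate is much faster than Grignard attack on the hindered ester and puts the ethyl group on the ring with the double bond in place.

Step 5
Reactants: 9
Product: 10 (2S)-2-[(1S,4S,5R)-5-(but-1-en-2-yl)-2-ethyl-4-methylcyclopent-2-en-1-yl]-2-[(triethylsilyl)oxy]propanal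
Conditions: iBu2AlH (1.1 equiv), CH2Cl2, −78 °C; aq. KNaC4H4O6
Reagents that add atoms: none
Why: Partial ester reduction stops at the chelated aluminium hemiacetal of the α-silyloxy ester, which gives the aldehyde on work-up without touching a stereocentre.

Step 6
Reactants: 11 methyl propanoate
Product: 12 3-ethylpenta-1,4-dien-3-ol
Conditions: CH2=CHMgBr (2.2 equiv), THF, −78 to 0 °C; aq. NH4Cl
Reagents that add atoms: vinylmagnesium bromide, C=C[Mg]Br
Why: Double Grignard addition to the ester gives the symmetrical divinyl carbinol, which has no stereocentre.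

Step 7
Reactants: 12
Product: 13 5-bromo-3-ethylpenta-1,3-diene (E/Z mixture)
Conditions: PBr3 (0.4 equiv), pyridine (cat.), Et2O, −20 °C
Reagents that add atoms: phosphorus tribromide, BrP(Br)Br
Why: Bromination with allylic transposition (SN2′-type) gives the primary pentadienyl bromide; its double-bond geometry does not matter because the derived allylmetal is fluxional and symmetrical about the central carbon.

Step 8
Reactants: 10; 13
Product: 16 (2S,3R)-2-[(1S,4S,5R)-5-(but-1-en-2-yl)-2-ethyl-4-methylcyclopent-2-en-1-yl]-4-ethenyl-4-ethylhex-5-ene-2,3-diol, via the pentadienylzinc bromide 14 (not isolated), via the triethylsilyl ether 15 (not isolated)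
Conditions: Zn dust, THF/sat. aq. NH4Cl, 0 °C; then 1 M HCl, THF, 0 °C
Reagents that add atoms: none
Why: Barbier-type zinc allylation in which the pentadienyl reagent bonds through its central carbon (SE2′, six-membered transition state, as for prenylzinc) to give a bis(vinyl) quaternary carbon that is not yet stereogenic; Felkin–Anh attack gives mainly the (3R) carbinol, a centre that is erased in step 9, and acid then removes the silyl group.

Step 9
Reactants: 16
Product: 18 (2S)-2-[(1S,4S,5R)-5-(but-1-en-2-yl)-2-ethyl-4-methylcyclopent-2-en-1-yl]-3-ethenyl-3-ethyl-2-methylpent-4-enal, via the cyclic orthoacetate 17 (not isolated)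
Conditions: MeC(OMe)3, PPTS (cat.), CH2Cl2, 23 °C; then BF3·OEt2, −78 to −40 °C
Reagents that add atoms: none
Why: Pinacol-type 1,2-shift through a cyclic orthoester: BF3 ionises 17 to the 1,3-dioxolan-2-ylium ion, the tertiary C–O bond breaks, and the doubly allylic quaternary carbon (a far better migrating group than hydride) moves from the carbinol carbon anti to the leaving oxygen, so the catalyst-set tertiary centre is inverted into the methyl-bearing quaternary stereocentre and the former carbinol carbon becomes the aldehyde.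

Step 10
Reactants: 18
Product: 19 (1S,3aS,4S,5R,7aR)-5-ethenyl-3,5,7-triethyl-1,4-dimethyl-3a,4,5,7a-tetrahydro-1H-indene-4-carbaldehyde
Conditions: RuCl2(L)(=CH–C6H4-2-OiPr) (5 mol%; L = trans-1,3-bis(2-isopropylphenyl)-4,5-diphenylimidazolidin-2-ylidene, enantiomer chosen for the C5 configuration of 19), toluene, 40 °C, Ar sparge
Reagents that add atoms: none
Why: Proposed new method: a catalyst-controlled ring-closing metathesis that chooses between the two diastereotopic vinyl groups on the quaternary carbon; both vinyl groups load onto ruthenium and exchange quickly, so the ratio is decided at ring closure onto the 1,1-disubstituted butenyl alkene (Curtin–Hammett), where the geared o-isopropylphenyl groups of the C2-symmetric carbene should disfavour one of the two ruthenacyclobutanes, closing ring B through the vinyl group that leaves the other vinyl cis to CHO (5R) against a substrate bias expected to be small because ethyl and vinyl are similar in size; the closest known reaction type is Ru- or Mo-catalysed asymmetric ring-closing metathesis that desymmetrises prochiral trienes.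

Step 11
Reactants: 19; 20 iodobenzene
Product: 21 (1S,3aS,4S,5R,7aR)-3,5,7-triethyl-1,4-dimethyl-5-[(E)-2-phenylethenyl]-3a,4,5,7a-tetrahydro-1H-indene-4-carbaldehyde
Conditions: Pd(OAc)2 (5 mol%), n-Bu4NCl, NaHCO3, DMF, 80 °C
Reagents that add atoms: none
Why: Heck reaction (Jeffery conditions): arylpalladium adds to the terminal carbon of the only monosubstituted alkene, and since the neighbouring carbon is quaternary, syn β-hydride elimination can only give the (E)-styrene; the trisubstituted ring alkenes and the non-enolisable aldehyde do not react.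

Step 12
Reactants: 21
Product: 22 (1S,3aS,4S,5R,7aR)-3,5,7-triethyl-1,4-dimethyl-5-[(E)-2-phenylethenyl]-3a,4,5,7a-tetrahydro-1H-indene-4-carboxylic acid
Conditions: NaClO2, NaH2PO4, 2-methylbut-2-ene, t-BuOH/H2O, 0 to 23 °C
Reagents that add atoms: sodium chlorite, [Na+].[O-]Cl=O
Why: Pinnick oxidation turns the hindered aldehyde into the acid without touching the alkenes (hypochlorous acid is scavenged) or any stereocentre.

## Compound list

1 | (S)-4-methylcyclopent-2-en-1-one | O=C1C[C@H](C)C=C1 | starting material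
2 | 2-bromobut-1-ene | C=C(Br)CC | starting material
3 | but-1-en-2-ylmagnesium bromide | C=C([Mg]Br)CC | intermediate
4 | bromomagnesium (3R,4S)-3-(but-1-en-2-yl)-4-methylcyclopent-1-en-1-olate | Br[Mg]OC1=C[C@H](C(=C)CC)[C@@H](C)C1 | intermediate
5 | triethyl{[(3R,4S)-3-(but-1-en-2-yl)-4-methylcyclopent-1-en-1-yl]oxy}silane | CC[Si](CC)(CC)OC1=C[C@H](C(=C)CC)[C@@H](C)C1 | intermediate
6 | methyl pyruvate | CC(=O)C(=O)OC | starting material
7 | methyl (2S)-2-[(1R,2R,3S)-2-(but-1-en-2-yl)-3-methyl-5-oxocyclopentyl]-2-[(triethylsilyl)oxy]propanoate | CC[Si](CC)(CC)O[C@](C)(C(=O)OC)[C@@H]1C(=O)C[C@H](C)[C@H]1C(=C)CC | intermediate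
8 | methyl (2S)-2-[(1R,4R,5R)-5-(but-1-en-2-yl)-4-methyl-2-{[(trifluoromethyl)sulfonyl]oxy}cyclopent-2-en-1-yl]-2-[(triethylsilyl)oxy]propanoate | CC[Si](CC)(CC)O[C@](C)(C(=O)OC)[C@@H]1C(OS(=O)(=O)C(F)(F)F)=C[C@H](C)[C@H]1C(=C)CC | intermediate
9 | methyl (2S)-2-[(1S,4S,5R)-5-(but-1-en-2-yl)-2-ethyl-4-methylcyclopent-2-en-1-yl]-2-[(triethylsilyl)oxy]propanoate | CC[Si](CC)(CC)O[C@](C)(C(=O)OC)[C@@H]1C(CC)=C[C@H](C)[C@H]1C(=C)CC | intermediate
10 | (2S)-2-[(1S,4S,5R)-5-(but-1-en-2-yl)-2-ethyl-4-methylcyclopent-2-en-1-yl]-2-[(triethylsilyl)oxy]propanal | CC[Si](CC)(CC)O[C@](C)(C=O)[C@@H]1C(CC)=C[C@H](C)[C@H]1C(=C)CC | intermediate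
11 | methyl propanoate | CCC(=O)OC | starting material
12 | 3-ethylpenta-1,4-dien-3-ol | CCC(O)(C=C)C=C | intermediate
13 | 5-bromo-3-ethylpenta-1,3-diene (E/Z mixture) | C=CC(CC)=CCBr | intermediate
14 | (3-ethylpenta-2,4-dien-1-yl)zinc bromide | Br[Zn]CC=C(CC)C=C | intermediate
15 | (2S,3R)-2-[(1S,4S,5R)-5-(but-1-en-2-yl)-2-ethyl-4-methylcyclopent-2-en-1-yl]-4-ethenyl-4-ethyl-2-[(triethylsilyl)oxy]hex-5-en-3-ol | CC[Si](CC)(CC)O[C@](C)([C@H](O)C(CC)(C=C)C=C)[C@@H]1C(CC)=C[C@H](C)[C@H]1C(=C)CC | intermediate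
16 | (2S,3R)-2-[(1S,4S,5R)-5-(but-1-en-2-yl)-2-ethyl-4-methylcyclopent-2-en-1-yl]-4-ethenyl-4-ethylhex-5-ene-2,3-diol | O[C@](C)([C@H](O)C(CC)(C=C)C=C)[C@@H]1C(CC)=C[C@H](C)[C@H]1C(=C)CC | intermediate
17 | (4S,5R)-4-[(1S,4S,5R)-5-(but-1-en-2-yl)-2-ethyl-4-methylcyclopent-2-en-1-yl]-5-(3-ethylpenta-1,4-dien-3-yl)-2-methoxy-2,4-dimethyl-1,3-dioxolane (both C2 epimers) | COC1(C)O[C@H](C(CC)(C=C)C=C)[C@@](C)(O1)[C@@H]2C(CC)=C[C@H](C)[C@H]2C(=C)CC | intermediate
18 | (2S)-2-[(1S,4S,5R)-5-(but-1-en-2-yl)-2-ethyl-4-methylcyclopent-2-en-1-yl]-3-ethenyl-3-ethyl-2-methylpent-4-enal | C=CC(CC)(C=C)[C@@](C)(C=O)[C@@H]1C(CC)=C[C@H](C)[C@H]1C(=C)CC | intermediate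
19 | (1S,3aS,4S,5R,7aR)-5-ethenyl-3,5,7-triethyl-1,4-dimethyl-3a,4,5,7a-tetrahydro-1H-indene-4-carbaldehyde | CCC1=C[C@](C=C)(CC)[C@@](C)(C=O)[C@@H]2C(CC)=C[C@H](C)[C@@H]12 | intermediate
20 | iodobenzene | Ic1ccccc1 | starting material
21 | (1S,3aS,4S,5R,7aR)-3,5,7-triethyl-1,4-dimethyl-5-[(E)-2-phenylethenyl]-3a,4,5,7a-tetrahydro-1H-indene-4-carbaldehyde | CCC1=C[C@](/C=C/c2ccccc2)(CC)[C@@](C)(C=O)[C@@H]2C(CC)=C[C@H](C)[C@@H]12 | intermediate
22 | (1S,3aS,4S,5R,7aR)-3,5,7-triethyl-1,4-dimethyl-5-[(E)-2-phenylethenyl]-3a,4,5,7a-tetrahydro-1H-indene-4-carboxylic acid | CCC1=C[C@](/C=C/c2ccccc2)(CC)[C@@](C)(C(=O)O)[C@@H]2C(CC)=C[C@H](C)[C@@H]12 | target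

## Step count and risks

Total step count: 12. Longest linear sequence: 10 (steps 1–5 and 8–12).

The three steps most likely to fail:

**Step 8.** The pentadienylzinc reagent may bond through a terminal carbon, or the neopentyl aldehyde may not react. The fallback sets out from 12 and 10 and comes back at 16. Dienol 12 is borylated directly with B2pin2 ([Pd(MeCN)4](BF4)2 catalyst, DMSO/MeOH) to give 2-(3-ethylpenta-2,4-dien-1-yl)-4,4,5,5-tetramethyl-1,3,2-dioxaborolane F1. Heating F1 with 10 in toluene is an allylboration that has to pass through the closed chair transition state and so bonds through the central carbon, giving the O-boryl adduct of 15, F2. Work-up with aqueous HCl hydrolyses the B–O and Si–O bonds to give 16.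

**Step 9.** The crowded diol may not form the orthoester, or hydride may migrate instead of carbon. The fallback sets out from 16 and comes back at 18. Mitsunobu cyclodehydration (PPh3, DIAD, toluene) activates the less hindered secondary hydroxyl, and the tertiary oxygen closes the trisubstituted epoxide F3 with inversion at the secondary carbon. Meinwald rearrangement (BF3·OEt2, or MeAl(OC6H2-4-Br-2,6-tBu2)2) opens the tertiary C–O bond while the quaternary carbon migrates anti to oxygen, which gives 18 with the same configuration.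

**Step 10 (the proposed new step).** The chiral catalyst may not override the substrate. The fallback uses known chemistry only, sets out from 18 and comes back at 22. Ring-closing metathesis with the achiral second-generation Hoveyda–Grubbs catalyst gives 19 together with its C5 epimer F4. Pinnick oxidation of the mixture gives the acids F5 (5R) and F6 (5S). Iodolactonisation (I2, NaHCO3, MeCN) converts only F5, in which the vinyl group is cis to the carboxyl group, into the neutral cis-fused iodolactone F7; F6 is removed by a bicarbonate wash. Zn in AcOH regenerates F5, and the Heck conditions of step 11 applied to F5 give 22.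

## Further compounds

F1 | step 8 | 2-(3-ethylpenta-2,4-dien-1-yl)-4,4,5,5-tetramethyl-1,3,2-dioxaborolane | C=CC(CC)=CCB1OC(C)(C)C(C)(C)O1
F2 | step 8 | 2-{[(2S,3R)-2-[(1S,4S,5R)-5-(but-1-en-2-yl)-2-ethyl-4-methylcyclopent-2-en-1-yl]-4-ethenyl-4-ethyl-2-[(triethylsilyl)oxy]hex-5-en-3-yl]oxy}-4,4,5,5-tetramethyl-1,3,2-dioxaborolane | CC[Si](CC)(CC)O[C@](C)([C@H](OB1OC(C)(C)C(C)(C)O1)C(CC)(C=C)C=C)[C@@H]2C(CC)=C[C@H](C)[C@H]2C(=C)CC
F3 | step 9 | (2S,3S)-2-[(1S,4S,5R)-5-(but-1-en-2-yl)-2-ethyl-4-methylcyclopent-2-en-1-yl]-3-(3-ethylpenta-1,4-dien-3-yl)-2-methyloxirane | C=CC(CC)(C=C)[C@@H]1O[C@@]1(C)[C@@H]2C(CC)=C[C@H](C)[C@H]2C(=C)CC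
F4 | step 10 | (1S,3aS,4S,5S,7aR)-5-ethenyl-3,5,7-triethyl-1,4-dimethyl-3a,4,5,7a-tetrahydro-1H-indene-4-carbaldehyde | CCC1=C[C@@](C=C)(CC)[C@@](C)(C=O)[C@@H]2C(CC)=C[C@H](C)[C@@H]12
F5 | step 10 | (1S,3aS,4S,5R,7aR)-5-ethenyl-3,5,7-triethyl-1,4-dimethyl-3a,4,5,7a-tetrahydro-1H-indene-4-carboxylic acid | CCC1=C[C@](C=C)(CC)[C@@](C)(C(=O)O)[C@@H]2C(CC)=C[C@H](C)[C@@H]12
F6 | step 10 | (1S,3aS,4S,5S,7aR)-5-ethenyl-3,5,7-triethyl-1,4-dimethyl-3a,4,5,7a-tetrahydro-1H-indene-4-carboxylic acid | CCC1=C[C@@](C=C)(CC)[C@@](C)(C(=O)O)[C@@H]2C(CC)=C[C@H](C)[C@@H]12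
F7 | step 10 | cis-fused γ-iodolactone of F5 (carboxyl oxygen on the inner carbon of the former C5 vinyl group, CH2I on that carbon, new CH–O centre unassigned) | CCC1=C[C@@]4(CC)C(CI)OC(=O)[C@@]4(C)[C@@H]2C(CC)=C[C@H](C)[C@@H]12
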